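The route cuts ring A of the isocoumarin into a 2-pyranone diene and a two-carbon ketene acetal. Ring A carries the lactone carbon C1 on C8a, the aryl ether oxygen on C8, an oxygen on C6 and C4 on C4a. Pyranone 11 holds the matching ester, aryloxy and methyl groups on its positions 5, 4 and 6, and 1,1-dimethoxyethene supplies isocoumarin C5 and C6. One thermal step forms C4a–C5 and C6–C7, expels CO2 and methanol, and delivers the aromatic ring with the hindered diaryl ether already in place. The ether is made beforehand by addition–elimination on a 4-chloropyranone; the lactone ring follows by toluate acylation.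

Key step: step 6

Remark: the target is achiral; intermediates 13 and 18 form as racemates and lose their stereocentres within the same step, so no stereodescriptors are needed.

Step 1
Reactants: 1 olivetol dimethyl ether (1,3-dimethoxy-5-pentylbenzene)
Product: 3 2,4-dimethoxy-6-pentylbenzaldehyde, via iminium salt 2 (not isolated)
Conditions: POCl3, DMF, 0 to 70 °C; then H2O
Reagents that add atoms: N,N-dimethylformamide, CN(C)C=O; water, O
Why: Vilsmeier–Haack formylation should take the ring position para to one methoxy group and ortho to the other, next to the pentyl chain, because the bulky chloroiminium electrophile avoids the position flanked by both methoxy groups.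

Step 2
Reactants: 3 2,4-dimethoxy-6-pentylbenzaldehyde
Product: 5 2,4-dimethoxy-6-pentylphenol, via aryl formate 4 (not isolated)
Conditions: mCPBA, CH2Cl2, 0 °C to rt; aq. NaHCO3 wash; then K2CO3 (cat.), MeOH, rt
Reagents that add atoms: mCPBA (3-chloroperoxybenzoic acid), O=C(OO)c1cccc(Cl)c1
Why: Baeyer–Villiger oxidation of an electron-rich benzaldehyde proceeds with aryl migration (a Dakin-type outcome), and mild methanolysis of the formate should free the phenol.

Step 3
Reactants: 6 methyl acetoacetate; 7 malonyl dichloride
Product: 8 methyl 4-hydroxy-6-methyl-2-oxo-2H-pyran-5-carboxylate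
Conditions: neat, 25 °C, 2–3 d; trituration with Et2O
Reagents that add atoms: none
Why: Double acylation of the β-keto ester by the 1,3-bis-electrophile (C-acylation at the active methylene and O-acylation of the enol) is the established malonyl dichloride condensation that gives 5-acyl-4-hydroxy-6-methyl-2-pyranones.

Step 4
Reactants: 8 methyl 4-hydroxy-6-methyl-2-oxo-2H-pyran-5-carboxylate
Product: 10 methyl 4-chloro-6-methyl-2-oxo-2H-pyran-5-carboxylate, via dichlorophosphate 9 (not isolated)
Conditions: POCl3, Et3N, MeCN, 80 °C; then ice–water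
Reagents that add atoms: phosphoryl chloride, O=P(Cl)(Cl)Cl
Why: Deoxychlorination of a vinylogous acid, in which the acidic 4-OH is phosphorylated and chloride substitutes at C4 by addition–elimination, is the standard way from 4-hydroxy-2-pyranones and 4-hydroxycoumarins to their 4-chloro compounds.

Step 5
Reactants: 5 2,4-dimethoxy-6-pentylphenol; 10 methyl 4-chloro-6-methyl-2-oxo-2H-pyran-5-carboxylate
Product: 11 methyl 4-(2,4-dimethoxy-6-pentylphenoxy)-6-methyl-2-oxo-2H-pyran-5-carboxylate
Conditions: K2CO3, MeCN, 25 to 50 °C
Reagents that add atoms: none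
Why: Addition–elimination (vinylogous acyl substitution) of the phenoxide at C4, which is β to the lactone carbonyl, should give the aryl vinyl ether; the phenoxide can only react at oxygen because both ortho positions and the para position are substituted, and chloride, unlike a sulfonate, offers no second electrophilic site at the leaving group.

Step 6
Reactants: 11 methyl 4-(2,4-dimethoxy-6-pentylphenoxy)-6-methyl-2-oxo-2H-pyran-5-carboxylate; 12 1,1-dimethoxyethene
Product: 15 methyl 2-(2,4-dimethoxy-6-pentylphenoxy)-4-methoxy-6-methylbenzoate, via bicyclic lactone adduct 13 (not isolated), via cyclohexadiene acetal 14 (not isolated)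
Conditions: 12 (6 equiv), toluene, 120 °C, sealed tube
Reagents that add atoms: none
Why: In an inverse-electron-demand Diels–Alder reaction the C3=C4–C5=C6 diene of pyranone 11, made electron-poor by the lactone carbonyl and the 5-ester, adds the electron-rich alkene 12 across C3 and C6 to give bridged lactone 13, which extrudes CO2 by retro-[4+2] to diene 14 and then loses methanol from the acetal to aromatise. The closest known reaction type is the cycloaddition of methyl coumalate and other 5-alkoxycarbonyl-2-pyranones with ketene acetals, which gives 4-alkoxybenzoates through the same loss of CO2 and alcohol. Ring A is closed intermolecularly by the [4+2] cycloaddition itself, both new bonds (isocoumarin C4a–C5 and C6–C7) forming across the diene termini, so no separate cyclisation is involved. The two bridgehead centres of 13 are transient, racemic and erased on aromatisation, so no stereocontrol is required. The step needs a single regiochemistry, the CH2 of 12 bonding to the methyl-bearing pyranone C6 and the acetal carbon to C3; matched polarisation secures it, since C6 is the electrophilic terminus (β to the ester and vinylogous to the lactone carbonyl), C3 is the donor-flanked terminus, and the CH2 is the nucleophilic end of the ketene acetal. The aryloxy group should stay on C4 because no base or nucleophile stronger than the neutral alkene is present.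

Step 7
Reactants: 15 methyl 2-(2,4-dimethoxy-6-pentylphenoxy)-4-methoxy-6-methylbenzoate; 16 N-methoxy-N-methylhexanamide
Product: 19 methyl 2-(2,4-dimethoxy-6-pentylphenoxy)-4-methoxy-6-(2-oxoheptyl)benzoate, via benzylic lithium species 17 (not isolated), via tetrahedral lithium adduct 18 (not isolated)
Conditions: LiN(iPr)2 (LDA, 1.2 equiv), THF, −78 °C; then 16, −78 to 0 °C; then 1 M HCl
Reagents that add atoms: none
Why: Lateral lithiation of an ortho-toluate gives a benzylic anion stabilised by the neighbouring ester, and its acylation by a Weinreb amide (Weinreb ketone synthesis) should stop at the ketone because the chelated tetrahedral adduct survives until the acidic quench.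

Step 8
Reactants: 19 methyl 2-(2,4-dimethoxy-6-pentylphenoxy)-4-methoxy-6-(2-oxoheptyl)benzoate
Product: 20 8-(2,4-dimethoxy-6-pentylphenoxy)-6-methoxy-3-pentyl-1H-isochromen-1-one
Conditions: TsOH·H2O (0.2 equiv), toluene, 110 °C, MeOH distilled off
Reagents that add atoms: none
Why: Acid-catalysed enol lactonisation, a 6-exo-trig attack of the enol oxygen of the benzylic ketone on the ortho ester with loss of methanol, should give the conjugated isocoumarin ring, driven by removal of methanol.

Step 9
Reactants: 20 8-(2,4-dimethoxy-6-pentylphenoxy)-6-methoxy-3-pentyl-1H-isochromen-1-one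
Product: 22 8-(2,4-dihydroxy-6-pentylphenoxy)-6-hydroxy-3-pentyl-1H-isochromen-1-one, via tris(dibromoboryl) ether 21 (not isolated)
Conditions: BBr3 (8 equiv), CH2Cl2, −78 °C to rt; then H2O
Reagents that add atoms: none
Why: Lewis-acid ether cleavage with BBr3 should remove the three aryl methyl ethers by bromide attack on the methyl groups, while the diaryl ether (no carbon open to SN2 attack) and the enol lactone are expected to survive.

Compound list
1 | olivetol dimethyl ether (1,3-dimethoxy-5-pentylbenzene) | CCCCCc1cc(OC)cc(OC)c1 | starting material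
2 | (2,4-dimethoxy-6-pentylbenzylidene)dimethylammonium dichlorophosphate (not isolated) | CCCCCc1cc(OC)cc(OC)c1C=[N+](C)C.[O-]P(=O)(Cl)Cl | intermediate
3 | 2,4-dimethoxy-6-pentylbenzaldehyde | CCCCCc1cc(OC)cc(OC)c1C=O | intermediate
4 | 2,4-dimethoxy-6-pentylphenyl formate (not isolated) | CCCCCc1cc(OC)cc(OC)c1OC=O | intermediate
5 | 2,4-dimethoxy-6-pentylphenol | CCCCCc1cc(OC)cc(OC)c1O | intermediate
6 | methyl acetoacetate | COC(=O)CC(C)=O | starting material
7 | malonyl dichloride | O=C(Cl)CC(=O)Cl | starting material
8 | methyl 4-hydroxy-6-methyl-2-oxo-2H-pyran-5-carboxylate | COC(=O)c1c(C)oc(=O)cc1O | intermediate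
9 | methyl 4-(dichlorophosphoryloxy)-6-methyl-2-oxo-2H-pyran-5-carboxylate (not isolated) | COC(=O)c1c(C)oc(=O)cc1OP(=O)(Cl)Cl | intermediate
10 | methyl 4-chloro-6-methyl-2-oxo-2H-pyran-5-carboxylate | COC(=O)c1c(C)oc(=O)cc1Cl | intermediate
11 | methyl 4-(2,4-dimethoxy-6-pentylphenoxy)-6-methyl-2-oxo-2H-pyran-5-carboxylate | COC(=O)c1c(C)oc(=O)cc1Oc1c(OC)cc(OC)cc1CCCCC | intermediate
12 | 1,1-dimethoxyethene | C=C(OC)OC | starting material
13 | methyl 5-(2,4-dimethoxy-6-pentylphenoxy)-8,8-dimethoxy-1-methyl-3-oxo-2-oxabicyclo[2.2.2]oct-5-ene-6-carboxylate (racemic, not isolated) | COC(=O)C1=C(Oc2c(OC)cc(OC)cc2CCCCC)C2C(=O)OC1(C)CC2(OC)OC | intermediate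
14 | methyl 6-(2,4-dimethoxy-6-pentylphenoxy)-4,4-dimethoxy-2-methylcyclohexa-1,5-diene-1-carboxylate (not isolated) | COC(=O)C1=C(C)CC(OC)(OC)C=C1Oc1c(OC)cc(OC)cc1CCCCC | intermediate
15 | methyl 2-(2,4-dimethoxy-6-pentylphenoxy)-4-methoxy-6-methylbenzoate | COC(=O)c1c(C)cc(OC)cc1Oc1c(OC)cc(OC)cc1CCCCC | intermediate
16 | N-methoxy-N-methylhexanamide | CCCCCC(=O)N(C)OC | starting material
17 | methyl 2-(2,4-dimethoxy-6-pentylphenoxy)-6-(lithiomethyl)-4-methoxybenzoate (not isolated) | COC(=O)c1c(C[Li])cc(OC)cc1Oc1c(OC)cc(OC)cc1CCCCC | intermediate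
18 | methyl 2-(2,4-dimethoxy-6-pentylphenoxy)-6-{2-(lithiooxy)-2-[methoxy(methyl)amino]heptyl}-4-methoxybenzoate (racemic, not isolated) | COC(=O)c1c(CC(CCCCC)(O[Li])N(C)OC)cc(OC)cc1Oc1c(OC)cc(OC)cc1CCCCC | intermediate
19 | methyl 2-(2,4-dimethoxy-6-pentylphenoxy)-4-methoxy-6-(2-oxoheptyl)benzoate | COC(=O)c1c(CC(=O)CCCCC)cc(OC)cc1Oc1c(OC)cc(OC)cc1CCCCC | intermediate
20 | 8-(2,4-dimethoxy-6-pentylphenoxy)-6-methoxy-3-pentyl-1H-isochromen-1-one | CCCCCc1cc2cc(OC)cc(Oc3c(OC)cc(OC)cc3CCCCC)c2c(=O)o1 | intermediate
21 | 8-[2,4-bis(dibromoboryloxy)-6-pentylphenoxy]-6-(dibromoboryloxy)-3-pentyl-1H-isochromen-1-one (not isolated) | CCCCCc1cc2cc(OB(Br)Br)cc(Oc3c(OB(Br)Br)cc(OB(Br)Br)cc3CCCCC)c2c(=O)o1 | intermediate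
22 | 8-(2,4-dihydroxy-6-pentylphenoxy)-6-hydroxy-3-pentyl-1H-isochromen-1-one (CNP0213708.0) | CCCCCc1cc2cc(O)cc(Oc3c(O)cc(O)cc3CCCCC)c2c(=O)o1 | target

Total step count: 9
Longest linear sequence: 7 steps (steps 1, 2, 5, 6, 7, 8, 9; the branch through steps 3 and 4 is equally long)

Steps most likely to fail

Step 6. The aryloxy group donates into the diene and the 6-methyl group shields the electrophilic terminus, so the cycloaddition may be too slow and the ketene acetal may oligomerise or hydrolyse before it adds. The fallback gives up the cycloaddition and makes the diaryl ether on a preformed ring A. It sets out from phenol 5. Purchased methyl 2-hydroxy-4-methoxy-6-methylbenzoate (sparassol) F1 would be converted with Tf2O and pyridine in CH2Cl2 into methyl 4-methoxy-6-methyl-2-(trifluoromethylsulfonyloxy)benzoate F2. F2 and 5 would then be joined by palladium-catalysed C–O coupling (Pd(OAc)2, 2-di-tert-butylphosphino-2′,4′,6′-triisopropylbiphenyl, K3PO4, toluene, 100 °C). The fallback comes back to the route at compound 15.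

Step 5. The doubly ortho-substituted phenoxide may add too slowly at C4, and attack at the lactone carbonyl or at C6 may open the pyranone ring instead of substituting. The fallback reverses the order of events and sets out from chloropyranone 10. Heating 10 with 12 as in step 6 should lead, through methyl 5-chloro-8,8-dimethoxy-1-methyl-3-oxo-2-oxabicyclo[2.2.2]oct-5-ene-6-carboxylate F3 and methyl 6-chloro-4,4-dimethoxy-2-methylcyclohexa-1,5-diene-1-carboxylate F4, to methyl 2-chloro-4-methoxy-6-methylbenzoate F5. This diene is more electron-poor than 11. F5, activated by its ortho ester, would then be coupled with phenol 5 under palladium catalysis (Pd(OAc)2, 2-di-tert-butylphosphino-2′,4′,6′-triisopropylbiphenyl, K3PO4, toluene, 100 °C). The fallback comes back to the route at compound 15.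

Step 7. The benzylic anion may condense with the ester of toluate that is not yet deprotonated, and proton transfer between anion and product may leave the acylation incomplete. The fallback removes the electrophilic ester before the anion is made and sets out from compound 15. Saponification (KOH, DMSO–H2O, 100 °C) should give 2-(2,4-dimethoxy-6-pentylphenoxy)-4-methoxy-6-methylbenzoic acid F6. Double deprotonation with LiN(iPr)2 (2.2 equiv, THF, −78 to 0 °C) should give lithium 2-(2,4-dimethoxy-6-pentylphenoxy)-6-(lithiomethyl)-4-methoxybenzoate F7, whose carboxylate cannot be attacked. Acylation with 16 should pass through the lithium carboxylate of the tetrahedral lithium adduct F8 and give, on acidic work-up, 2-(2,4-dimethoxy-6-pentylphenoxy)-4-methoxy-6-(2-oxoheptyl)benzoic acid F9. Cyclodehydration of this keto acid with Ac2O at 100 °C is the classical isocoumarin closure. The fallback comes back to the route at compound 20.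

Further compounds
F1 | step 6 | methyl 2-hydroxy-4-methoxy-6-methylbenzoate (sparassol, purchased) | COC(=O)c1c(C)cc(OC)cc1O
F2 | step 6 | methyl 4-methoxy-6-methyl-2-(trifluoromethylsulfonyloxy)benzoate | COC(=O)c1c(C)cc(OC)cc1OS(=O)(=O)C(F)(F)F
F3 | step 5 | methyl 5-chloro-8,8-dimethoxy-1-methyl-3-oxo-2-oxabicyclo[2.2.2]oct-5-ene-6-carboxylate (racemic) | COC(=O)C1=C(Cl)C2C(=O)OC1(C)CC2(OC)OC
F4 | step 5 | methyl 6-chloro-4,4-dimethoxy-2-methylcyclohexa-1,5-diene-1-carboxylate | COC(=O)C1=C(C)CC(OC)(OC)C=C1Cl
F5 | step 5 | methyl 2-chloro-4-methoxy-6-methylbenzoate | COC(=O)c1c(C)cc(OC)cc1Cl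
F6 | step 7 | 2-(2,4-dimethoxy-6-pentylphenoxy)-4-methoxy-6-methylbenzoic acid | OC(=O)c1c(C)cc(OC)cc1Oc1c(OC)cc(OC)cc1CCCCC
F7 | step 7 | lithium 2-(2,4-dimethoxy-6-pentylphenoxy)-6-(lithiomethyl)-4-methoxybenzoate | [Li]OC(=O)c1c(C[Li])cc(OC)cc1Oc1c(OC)cc(OC)cc1CCCCC
F8 | step 7 | lithium 2-(2,4-dimethoxy-6-pentylphenoxy)-6-{2-(lithiooxy)-2-[methoxy(methyl)amino]heptyl}-4-methoxybenzoate (racemic) | [Li]OC(=O)c1c(CC(CCCCC)(O[Li])N(C)OC)cc(OC)cc1Oc1c(OC)cc(OC)cc1CCCCC
F9 | step 7 | 2-(2,4-dimethoxy-6-pentylphenoxy)-4-methoxy-6-(2-oxoheptyl)benzoic acid | OC(=O)c1c(CC(=O)CCCCC)cc(OC)cc1Oc1c(OC)cc(OC)cc1CCCCC
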